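The open intermediate is what I follow through these flasks.

    free catalyst + open intermediate ⇌ catalyst intermediate (K1 = 0.71 /M, k1 = 19 /M/s, Ea1 = 38.0 kJ/mol, ΔH1 = −16.0 kJ/mol)
    substrate + open intermediate → side product (k2 = 7.1 × 10⁻⁴ /M/s, Ea2 = 78.0 kJ/mol)
    substrate + free catalyst → free catalyst + open intermediate (k3 = 0.89 /M/s, Ea3 = 36.0 kJ/mol)
    partner + catalyst intermediate → free catalyst + target (k4 = 0.60 /M/s, Ea4 = 37.0 kJ/mol)
    (constants at 35 °C)

all flasks: substrate 1.0 M; partner 0.700 M; free catalyst 2.0 mM; time 1.0 h

|  | temperature | remark |
|---|---|---|
| dawn | 95 °C |  |
| autumn |  | at 35 °C until 20 min, from then on at 95 °C |
| dusk | 65 °C |  |
| winter | 35 °C |  |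

- in percentages every species weighs as the substrate in it: one side product counts as two
- all constants are for 35 °C and move with temperature by the activation energies and enthalpies

1. the flask with the highest amount of target, in percent of the substrate charged ("all alike" if they lie within 1.5 percentage points) (dawn / autumn / dusk / winter / all alike)
2. final target, as a percentage of the substrate charged, in dawn
3. final target, as a percentage of the substrate charged, in autumn
4. final target, as a percentage of the substrate charged, in dusk
5. final target, as a percentage of the substrate charged, in winter

The opening step makes open intermediate from substrate on the free catalyst. The burning step, to side product, eats one substrate and one open intermediate. Both rates carry the substrate as a factor, so their balance does not depend on how much substrate stands. They balance at a ceiling Ic: the opening constant times the catalyst charge, divided by the burning constant, with the catalyst taken as free. Winter has Ic = 2.51 M, more than the charge. Dusk has 0.586 M. Dawn has 0.173 M, less than the charge.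

I solve both ends, with coupling set aside. For Ic far below the charge, the open intermediate ends near Ic. For Ic far above the charge, it ends near the charge. The simple join is W = Ic·cA/(Ic + cA), with cA the substrate charge, and dawn gets 0.148 M.

But that lies below the ceiling that dawn's open intermediate should reach, so the join is crude. Per substrate lost, the open intermediate changes by (Ic − I)/(Ic + I). Integrated, this gives cA = −W − 2·Ic·ln(1 − W/Ic). I put the join into this relation once.

The result is the survivor share, the selectivity of the flask: the part of the charge standing as open intermediate, free or on the catalyst, or as target when the substrate is gone. For dawn it is 16.7%. For dusk it is 40.4%, and for winter 72.6%.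

One doubt is the bound catalyst. Dawn keeps a free share near 95.7%, but winter could fall to 66.0%, which lowers its ceiling. Yet I have not counted the open intermediate that coupling draws off, which acts the other way, so I leave winter uncorrected and distrust it a little.

A second doubt is that a survivor must still couple with the partner to become target. In dusk, the coupling exponent over the hour, with partner taken at its mean, is 3.16, so dusk gives 38.7%. Dawn's exponent is 7.19, larger than dusk's, so I take 16.7% for dawn.

For winter, allowing for the opening time and for bound catalyst, the exponent is 1.44 with partner at full charge, and 0.693 with partner half used by the survivors. Both stand below dusk's exponent. So I put winter between 36.3% and 55.4%.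

Autumn starts as winter does. At the change, I reckon about 11.8% of the substrate remains in autumn. In the heat I take the worst case, that each remaining substrate burns with one open intermediate. That puts autumn's survivors near 49.0%. With the constants of dawn, partner at its mean and the remaining 40.0 min, the coupling exponent is 3.54, so autumn gives 47.6%. Winter's upper figure stands above this, but it assumes unspent partner, so I lean to autumn.

The forecast names autumn, with 18.5% for dawn, 50% for autumn, 37% for dusk and 42% for winter: “Starting cold lets the substrate open cleanly”.

The flasks give autumn: 17.8% in dawn, 52.8% in autumn, 38.1% in dusk and 41.9% in winter. Dawn's side product ends at 82.2%, and my survivor share for dawn was 16.7%. Winter's survivors are still split at the end: target 41.9% and open intermediate 30.9%, against my 72.6%.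

At 80 °C, the same repeat of dawn has a ceiling of 0.310 M, and the survivor share comes to 26.8%. The computed flask ends with target 27.6% and side product 71.9%.

The constants used here were drawn at random within sensible limits; the run is a simulation.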